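**Retrosynthetic overview**

1. Target 15 comes from aldehyde 14 by one global i-Bu2AlH reduction (aldehyde, ethyl enoate, aryl pivalate); 14 comes from dimethyl acetal 13 by hydrolysis.
2. Key disconnection: the 1,4-dioxane ring of 13 is made by oxidative ring contraction of the seven-membered cyclic aryl enol ether 11 (a 2-aryl-2H-1,5-benzodioxepine). The ring oxygen on the arene carbon next to the methoxy group shifts from enol ether carbon C4 to C3, and C4 leaves the ring as the acetal (later CH2OH) carbon.
3. Enabling feature: in the target, dioxane carbon C3 (bonded to ring oxygen O4) carries an exocyclic oxygenated carbon (CH2OH). The unit O4–C3(–CH2O) is the 1,2-oxygen-shifted form of an O–CH=CH enol ether inside a benzodioxepine, and the aryl-bearing neighbour C2 is an existing stereocentre that steers the new one trans.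
4. 11 comes from 10 by ring-closing metathesis (propenyl ether plus 1-arylallyl ether); 10 comes from phenol 9 and carbonate 5 by iridium-catalysed asymmetric allylic etherification, which sets the benzylic stereocentre.
5. 9 is made from 5-hydroxyvanillin 6 (three steps) and 5 from syringaldehyde 1 (four steps). Ring order: both benzene rings are bought, then the seven-membered ring (step 9), then the dioxane ring (step 10).

Key step: step 10

Remarks on the chemistry: the (Ra,Rc,Rc) phosphoramidite is assumed, by analogy with cinnamyl carbonate/phenoxide couplings, to give the R ether 10 (its enantiomer is used if the sense is opposite); the benzylic carbon keeps its geometry throughout, and its descriptor changes from R (10, 11) to S (13–15) only because the CIP priorities change.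

**Route**

Step 1
Reactants: 1 syringaldehyde (4-hydroxy-3,5-dimethoxybenzaldehyde)
Product: 2 ethyl (E)-sinapate, ethyl (E)-3-(4-hydroxy-3,5-dimethoxyphenyl)prop-2-enoate
Conditions: Ph3P=CHCO2Et (1.2 equiv), toluene, 90 °C
Reagents that add atoms: ethyl (triphenylphosphoranylidene)acetate, CCOC(=O)C=P(c1ccccc1)(c1ccccc1)c1ccccc1
Why: Wittig olefination with a stabilised ylide, which tolerates the free phenol and should give the E enoate.

Step 2
Reactants: 2 ethyl (E)-sinapate
Product: 3 (E)-sinapyl alcohol, 4-[(E)-3-hydroxyprop-1-enyl]-2,6-dimethoxyphenol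
Conditions: i-Bu2AlH (4 equiv), toluene, −78 to 0 °C; aqueous potassium sodium tartrate
Reagents that add atoms: none
Why: 1,2-reduction of the conjugated ester by the aluminium hydride (one equivalent is consumed by the phenol) should give the allylic alcohol with the E alkene intact.

Step 3
Reactants: 3 (E)-sinapyl alcohol
Product: 4 4-[(E)-3-hydroxyprop-1-enyl]-2,6-dimethoxyphenyl pivalate
Conditions: PivCl (1.05 equiv), 1 M aqueous NaOH, CH2Cl2, n-Bu4NHSO4 (cat.), 0 °C
Reagents that add atoms: pivaloyl chloride, CC(C)(C)C(Cl)=O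
Why: Schotten–Baumann acylation under phase transfer, in which only the phenol is ionised, so the phenoxide is acylated and the allylic alcohol stays free.

Step 4
Reactants: 4 4-[(E)-3-hydroxyprop-1-enyl]-2,6-dimethoxyphenyl pivalate
Product: 5 tert-butyl (E)-3-(3,5-dimethoxy-4-pivaloyloxyphenyl)prop-2-enyl carbonate
Conditions: Boc2O (1.3 equiv), DMAP (10 mol%), CH2Cl2, 0 °C to rt
Reagents that add atoms: di-tert-butyl dicarbonate, CC(C)(C)OC(=O)OC(=O)OC(C)(C)C
Why: DMAP-catalysed carbonate formation at the primary allylic alcohol installs a leaving group that later releases only non-nucleophilic tert-butoxide, which spares the aryl pivalate.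

Step 5
Reactants: 6 5-hydroxyvanillin (3,4-dihydroxy-5-methoxybenzaldehyde)
Product: 7 4-(allyloxy)-3-hydroxy-5-methoxybenzaldehyde
Conditions: allyl bromide (1.05 equiv), Li2CO3, DMF, 45 °C
Reagents that add atoms: allyl bromide, C=CCBr
Why: Williamson etherification under weak-base control: the 4-OH para to the formyl group is the more acidic one, so the monophenoxide should be alkylated there.

Step 6
Reactants: 7 4-(allyloxy)-3-hydroxy-5-methoxybenzaldehyde
Product: 8 ethyl (E)-3-[4-(allyloxy)-3-hydroxy-5-methoxyphenyl]prop-2-enoate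
Conditions: Ph3P=CHCO2Et (1.2 equiv), toluene, 80 °C
Reagents that add atoms: ethyl (triphenylphosphoranylidene)acetate, CCOC(=O)C=P(c1ccccc1)(c1ccccc1)c1ccccc1
Why: Wittig olefination turns the aldehyde into the electron-poor E enoate, which should be inert to the metal hydride, the metathesis catalyst and the iodane of steps 7 to 10.

Step 7
Reactants: 8 ethyl (E)-3-[4-(allyloxy)-3-hydroxy-5-methoxyphenyl]prop-2-enoate
Product: 9 ethyl (E)-3-[3-hydroxy-5-methoxy-4-[(E)-prop-1-enyloxy]phenyl]prop-2-enoate
Conditions: [Ir(cod)(PMePh2)2]PF6 (2 mol%, activated with H2), THF, rt; chromatography on Et3N-washed silica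
Reagents that add atoms: none
Why: metal hydride catalysed isomerisation of an allyl ether to a propenyl ether (1,3-hydrogen shift), run at rt without acid so that the neighbouring phenol does not add to the new enol ether; the E/Z ratio is of no consequence because the methyl-bearing carbon is lost in step 9.

Step 8
Reactants: 9 ethyl (E)-3-[3-hydroxy-5-methoxy-4-[(E)-prop-1-enyloxy]phenyl]prop-2-enoate; 5 tert-butyl (E)-3-(3,5-dimethoxy-4-pivaloyloxyphenyl)prop-2-enyl carbonate
Product: 10 ethyl (E)-3-[3-[(1R)-1-(3,5-dimethoxy-4-pivaloyloxyphenyl)prop-2-enyloxy]-5-methoxy-4-[(E)-prop-1-enyloxy]phenyl]prop-2-enoate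
Conditions: 9 as lithium phenoxide (LiN(SiMe3)2, 1.0 equiv), [Ir(cod)Cl]2 (2 mol%), (Ra,Rc,Rc)-O,O'-(1,1'-binaphthalene-2,2'-diyl) N,N-bis(1-phenylethyl)phosphoramidite (4 mol%), THF, rt to 40 °C
Reagents that add atoms: none
Why: iridium-catalysed asymmetric allylic etherification of a cinnamyl-type carbonate by a phenoxide, which should be branched-selective, with the chiral phosphoramidite–iridium allyl complex setting the benzylic stereocentre as R.

Step 9
Reactants: 10 ethyl (E)-3-[3-[(1R)-1-(3,5-dimethoxy-4-pivaloyloxyphenyl)prop-2-enyloxy]-5-methoxy-4-[(E)-prop-1-enyloxy]phenyl]prop-2-enoate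
Product: 11 ethyl (E)-3-[(2R)-2-(3,5-dimethoxy-4-pivaloyloxyphenyl)-6-methoxy-2H-1,5-benzodioxepin-8-yl]prop-2-enoate
Conditions: second-generation Grubbs catalyst (5 mol%), 1,4-benzoquinone (10 mol%), toluene (5 mM), 60 °C; acid-free work-up
Reagents that add atoms: none
Why: ring-closing olefin metathesis between the terminal vinyl group and the propenyl enol ether (propene is lost), a closure of the kind used for allyl/propenyl diethers of catechols, with benzoquinone added to suppress double-bond migration so that the stereocentre is not touched.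

Step 10
Reactants: 11 ethyl (E)-3-[(2R)-2-(3,5-dimethoxy-4-pivaloyloxyphenyl)-6-methoxy-2H-1,5-benzodioxepin-8-yl]prop-2-enoate
Product: 13 ethyl (E)-3-[(2S,3R)-3-(dimethoxymethyl)-2-(3,5-dimethoxy-4-pivaloyloxyphenyl)-5-methoxy-2,3-dihydro-1,4-benzodioxin-7-yl]prop-2-enoate, via iodanyl mixed acetal 12 (not isolated)
Conditions: PhI(OH)OTs (1.1 equiv), NaHCO3 (3 equiv), MeOH, 3 Å molecular sieves, −30 to 0 °C
Reagents that add atoms: methanol, CO (both methoxy groups of the acetal in 13 and the C4 methoxy group of 12); [hydroxy(tosyloxy)iodo]benzene, Cc1ccc(cc1)S(=O)(=O)OI(O)c1ccccc1 (its PhI(OTs) unit is held only in 12 and is lost again)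
Why: Proposed new method: the electrophilic trivalent iodine reagent should add to C3 of the aryl enol ether anti to the C2 aryl group while methanol caps C4 as a mixed acetal (12); the C4–O5 ring bond, antiperiplanar to the C3–I bond, then migrates to C3 as iodobenzene leaves, pushed by the methoxy lone pair, and the methoxycarbenium ion so formed is trapped by methanol, so the seven-membered ring contracts to the 1,4-dioxane ring and the former ring carbon C4 becomes the exocyclic acetal carbon. The closest known reaction type is the oxidative ring contraction of cyclic enol ethers (3,4-dihydro-2H-pyrans and glycals to tetrahydrofurfural acetals and 2,5-anhydro sugars) by Tl(NO3)3 or aryl-λ3-iodanes; migration of an aryl ether oxygen in a benzo-fused seven-membered ring has not been shown. The dioxane ring closes by a 1,2-shift of oxygen through a three-membered (O, C4, C3) bridged transition state, that is an intramolecular displacement at C3 with inversion and no open-chain intermediate. The new stereocentre (C3 of 13) is fixed by two stereospecific events, anti addition of iodine relative to the existing C2 aryl stereocentre and inversion at C3 during the shift, which together place the acetal carbon trans to the aryl group, while C2 itself is not touched. The step needs the oxygen shift from C4 to win over a 1,2-aryl shift from C2, over plain solvolysis and over acid ionisation of the vinylogous acetal; the electron-poor pivaloyloxyaryl group (poor migrating group, no benzylic cation), the acetal oxygen push at C4 and the NaHCO3 buffer are meant to secure this, and the acrylate and both arenes are too electron-poor to compete with the enol ether for the iodane.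

Step 11
Reactants: 13 ethyl (E)-3-[(2S,3R)-3-(dimethoxymethyl)-2-(3,5-dimethoxy-4-pivaloyloxyphenyl)-5-methoxy-2,3-dihydro-1,4-benzodioxin-7-yl]prop-2-enoate
Product: 14 ethyl (E)-3-[(2S,3R)-2-(3,5-dimethoxy-4-pivaloyloxyphenyl)-3-formyl-5-methoxy-2,3-dihydro-1,4-benzodioxin-7-yl]prop-2-enoate
Conditions: CF3CO2H/H2O (4:1), CH2Cl2, 0 °C to rt; crude aldehyde used at once
Reagents that add atoms: water, O
Why: acid-catalysed acetal hydrolysis, in which the electron-poor pivaloyloxyaryl group should keep the benzylic aryl ether from ionising and the absence of base should avoid enolisation or beta-elimination of the alpha-aryloxy aldehyde.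

Step 12
Reactants: 14 ethyl (E)-3-[(2S,3R)-2-(3,5-dimethoxy-4-pivaloyloxyphenyl)-3-formyl-5-methoxy-2,3-dihydro-1,4-benzodioxin-7-yl]prop-2-enoate
Product: 15 4-[(2S,3S)-3-(hydroxymethyl)-7-[(E)-3-hydroxyprop-1-enyl]-5-methoxy-2,3-dihydro-1,4-benzodioxin-2-yl]-2,6-dimethoxyphenol (target)
Conditions: i-Bu2AlH (8 equiv), CH2Cl2, −78 to −20 °C; aqueous potassium sodium tartrate
Reagents that add atoms: none
Why: global hydride reduction by i-Bu2AlH should convert the aldehyde into the primary alcohol, the enoate into the E allylic alcohol by 1,2-reduction and the aryl pivalate into the free phenol, without affecting either stereocentre.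

**Compound list**

1 | syringaldehyde | COc1cc(C=O)cc(OC)c1O | starting material
2 | ethyl (E)-sinapate | CCOC(=O)/C=C/c1cc(OC)c(O)c(OC)c1 | intermediate
3 | (E)-sinapyl alcohol | OC/C=C/c1cc(OC)c(O)c(OC)c1 | intermediate
4 | 4-[(E)-3-hydroxyprop-1-enyl]-2,6-dimethoxyphenyl pivalate | OC/C=C/c1cc(OC)c(OC(=O)C(C)(C)C)c(OC)c1 | intermediate
5 | tert-butyl (E)-3-(3,5-dimethoxy-4-pivaloyloxyphenyl)prop-2-enyl carbonate | CC(C)(C)OC(=O)OC/C=C/c1cc(OC)c(OC(=O)C(C)(C)C)c(OC)c1 | intermediate
6 | 5-hydroxyvanillin (3,4-dihydroxy-5-methoxybenzaldehyde) | COc1cc(C=O)cc(O)c1O | starting material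
7 | 4-(allyloxy)-3-hydroxy-5-methoxybenzaldehyde | C=CCOc1c(O)cc(C=O)cc1OC | intermediate
8 | ethyl (E)-3-[4-(allyloxy)-3-hydroxy-5-methoxyphenyl]prop-2-enoate | CCOC(=O)/C=C/c1cc(O)c(OCC=C)c(OC)c1 | intermediate
9 | ethyl (E)-3-[3-hydroxy-5-methoxy-4-[(E)-prop-1-enyloxy]phenyl]prop-2-enoate | CCOC(=O)/C=C/c1cc(O)c(O/C=C/C)c(OC)c1 | intermediate
10 | ethyl (E)-3-[3-[(1R)-1-(3,5-dimethoxy-4-pivaloyloxyphenyl)prop-2-enyloxy]-5-methoxy-4-[(E)-prop-1-enyloxy]phenyl]prop-2-enoate | CCOC(=O)/C=C/c1cc(O[C@H](C=C)c2cc(OC)c(OC(=O)C(C)(C)C)c(OC)c2)c(O/C=C/C)c(OC)c1 | intermediate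
11 | ethyl (E)-3-[(2R)-2-(3,5-dimethoxy-4-pivaloyloxyphenyl)-6-methoxy-2H-1,5-benzodioxepin-8-yl]prop-2-enoate | CCOC(=O)/C=C/c1cc2c(c(OC)c1)OC=C[C@@H](O2)c1cc(OC)c(OC(=O)C(C)(C)C)c(OC)c1 | intermediate
12 | iodanyl mixed acetal: the 4-methoxy-3-[phenyl(tosyloxy)-λ3-iodanyl]-3,4-dihydro adduct of 11, iodine trans to the C2 aryl group and trans to the C4 methoxy group | CCOC(=O)/C=C/c1cc2c(c(OC)c1)O[C@H](OC)[C@@H](I(c3ccccc3)OS(=O)(=O)c3ccc(C)cc3)[C@@H](O2)c1cc(OC)c(OC(=O)C(C)(C)C)c(OC)c1 | intermediate (not isolated)
13 | ethyl (E)-3-[(2S,3R)-3-(dimethoxymethyl)-2-(3,5-dimethoxy-4-pivaloyloxyphenyl)-5-methoxy-2,3-dihydro-1,4-benzodioxin-7-yl]prop-2-enoate (trans) | COc1cc([C@@H]2Oc3cc(/C=C/C(=O)OCC)cc(OC)c3O[C@H]2C(OC)OC)cc(OC)c1OC(=O)C(C)(C)C | intermediate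
14 | ethyl (E)-3-[(2S,3R)-2-(3,5-dimethoxy-4-pivaloyloxyphenyl)-3-formyl-5-methoxy-2,3-dihydro-1,4-benzodioxin-7-yl]prop-2-enoate (trans) | COc1cc([C@@H]2Oc3cc(/C=C/C(=O)OCC)cc(OC)c3O[C@H]2C=O)cc(OC)c1OC(=O)C(C)(C)C | intermediate
15 | 4-[(2S,3S)-3-(hydroxymethyl)-7-[(E)-3-hydroxyprop-1-enyl]-5-methoxy-2,3-dihydro-1,4-benzodioxin-2-yl]-2,6-dimethoxyphenol | COc1cc([C@@H]2Oc3cc(/C=C/CO)cc(OC)c3O[C@H]2CO)cc(OC)c1O | target

**Step count**

Total steps: 12. Longest linear sequence: 9 steps (1 → 2 → 3 → 4 → 5 → 10 → 11 → 13 → 14 → 15; steps 1, 2, 3, 4, 8, 9, 10, 11, 12).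

**Steps most likely to fail**

Step 10 (Proposed new method). What may go wrong: a 1,2-aryl shift from C2 or plain solvolysis at C3 may outrun the oxygen shift, acid may ionise the vinylogous acetal of 11 before it is oxidised, or iodine may add syn to the aryl group and give the cis isomer. The fallback uses known reactions and makes the ring contraction stepwise; it sets out from 11 and returns at 14. 11 is treated with N-bromosuccinimide in THF/H2O at 0 °C. Bromine should add to C3 anti to the aryl group, water adds to C4 and the aryl hemiacetal opens, giving ethyl (E)-3-[3-[(1S,2S)-2-bromo-1-(3,5-dimethoxy-4-pivaloyloxyphenyl)-3-oxopropoxy]-4-hydroxy-5-methoxyphenyl]prop-2-enoate F1 (bromohydrin formation of an enol ether). NaHCO3 in MeCN then closes the dioxane ring by intramolecular Williamson displacement of bromide by the phenoxide (6-exo-tet, inversion), which should give aldehyde 14 with the same trans arrangement; step 12 follows.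

Step 8. What may go wrong: slow attack of the hindered ortho-alkoxy phenoxide, a low branched-to-linear ratio, or re-ionisation of the product ether by the catalyst with erosion of enantiopurity. The fallback replaces catalytic allylic substitution by a Mitsunobu etherification with inversion; it sets out from 1 and 9 and returns at 10. Syringaldehyde 1 is acylated (PivCl, Et3N, CH2Cl2) to 4-formyl-2,6-dimethoxyphenyl pivalate F2. CH2=CHMgBr in THF at −78 °C adds to the aldehyde to give racemic 4-(1-hydroxyprop-2-enyl)-2,6-dimethoxyphenyl pivalate F3. Kinetic resolution with Candida antarctica lipase B and vinyl acetate should leave 4-[(1S)-1-hydroxyprop-2-enyl]-2,6-dimethoxyphenyl pivalate F4, while the R enantiomer is converted into its acetate, 4-[(1R)-1-acetoxyprop-2-enyl]-2,6-dimethoxyphenyl pivalate F5, which is removed. F4 and phenol 9 are then coupled with PPh3 and diisopropyl azodicarboxylate in toluene at 0 °C, which should give 10 by SN2 inversion.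

Step 7. What may go wrong: addition of the free ortho phenol to the newly formed enol ether (cyclic acetal formation) during isomerisation or on silica, or catalyst inhibition by the phenol.

**Further compounds**

F1 | step 10 | ethyl (E)-3-[3-[(1S,2S)-2-bromo-1-(3,5-dimethoxy-4-pivaloyloxyphenyl)-3-oxopropoxy]-4-hydroxy-5-methoxyphenyl]prop-2-enoate | COc1cc([C@H](Oc2cc(/C=C/C(=O)OCC)cc(OC)c2O)[C@H](Br)C=O)cc(OC)c1OC(=O)C(C)(C)C
F2 | step 8 | 4-formyl-2,6-dimethoxyphenyl pivalate | COc1cc(C=O)cc(OC)c1OC(=O)C(C)(C)C
F3 | step 8 | racemic 4-(1-hydroxyprop-2-enyl)-2,6-dimethoxyphenyl pivalate | C=CC(O)c1cc(OC)c(OC(=O)C(C)(C)C)c(OC)c1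
F4 | step 8 | 4-[(1S)-1-hydroxyprop-2-enyl]-2,6-dimethoxyphenyl pivalate | C=C[C@H](O)c1cc(OC)c(OC(=O)C(C)(C)C)c(OC)c1
F5 | step 8 | 4-[(1R)-1-acetoxyprop-2-enyl]-2,6-dimethoxyphenyl pivalate | C=C[C@@H](OC(C)=O)c1cc(OC)c(OC(=O)C(C)(C)C)c(OC)c1
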